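**Strategy.** The target is a cis-fused (H-5/CH3-20 syn) labdane whose C8–C9–C10 triad is the carbonyl, α- and β-carbon of a ring-B enone. Everything rests on one three-component event on octalone 10 (C8=O, C9=C10, with C4 and C5 already fixed): lithium dimethylcuprate delivers C20 to the ring-fusion carbon C10 and the regiodefined C8–C9 enolate is alkylated by methyl bromoacetate, creating C10–C20, C9–C11 and both remaining stereocentres without closing a ring. The step exploits the C8(=O)–C9=C10 enone of ring B and the C4/C5 stereocentres of ring A, whose axial C18 methyl blocks the α-face. Octalone 10 comes from an aryl-directed annulation; Negishi coupling completes the side chain.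

Key step: step 6

Remarks on the chemistry (labdane numbering for atoms, naphthalene numbering in names):
- Assumption: the SMILES is read literally. H-5, CH3-20, C11 and the C19 ester lie on one face (cis-decalin; 1S,4aR,5S,8aS), and the side-chain alkene is E (C12 cis to C15).
- C19 is carried through steps 1–2 as a phenyl ring. A methyl and a vinyl or ester group on C4 are too alike to differentiate the two faces of C5, whereas a pseudoaxial phenyl should. The ring is degraded to CO2H before any C=C bond exists.
- Neither C5 epimer of octalone 10 is expected to be strongly favoured at equilibrium. C5 is therefore set kinetically (step 2), and steps 3–5 avoid equilibrating conditions.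

**Route**

Step 1
Reactants: 1 3-methylcyclohex-2-en-1-one; 2 phenyllithium
Product: 5 (S)-trimethyl[(3-methyl-3-phenylcyclohex-1-en-1-yl)oxy]silane, via dimethyl(phenyl)aluminium 3 (not isolated), via aluminium enolate 4 (not isolated)
Conditions: 2, Me2AlCl, pentane/Et2O, 0 °C; then 1, CuTC (5 mol %), chiral phosphinamine ligand (SimplePhos type, 6 mol %, antipode giving S at C4), Et2O, −30 °C; then TMSOTf, −30 → 0 °C
Reagents that add atoms: trimethylsilyl trifluoromethanesulfonate, C[Si](C)(C)OS(=O)(=O)C(F)(F)F; dimethylaluminium chloride, C[Al](C)Cl (aluminium in 3 and 4 only)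
Why: Copper-catalysed asymmetric conjugate addition of an arylaluminium to a β-substituted cyclohexenone sets the C4 quaternary centre under ligand control (the phenyl is the latent C19 carboxyl), and O-silylation of the aluminium enolate locks the enol ether regiospecifically toward C5.

Step 2
Reactants: 5 (S)-trimethyl[(3-methyl-3-phenylcyclohex-1-en-1-yl)oxy]silane; 6 methyl vinyl ketone (but-3-en-2-one)
Product: 7 (2R,3S)-3-methyl-2-(3-oxobutyl)-3-phenylcyclohexan-1-one
Conditions: BF3·OEt2 (1.2 equiv), i-PrOH (1.2 equiv), CH2Cl2/MeNO2, −78 °C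
Reagents that add atoms: none
Why: Mukaiyama–Michael addition in which C5 attacks the BF3-activated enone along the axial trajectory anti to the pseudoaxial phenyl on C4 (phenyl geminal to methyl prefers the axial site and screens its own face), so that C6 should end trans to phenyl and H-5 cis to it (2R), while i-PrOH takes up the silyl group.

Step 3
Reactants: 7 (2R,3S)-3-methyl-2-(3-oxobutyl)-3-phenylcyclohexan-1-one
Product: 8 (1S,2R)-1-methyl-3-oxo-2-(3-oxobutyl)cyclohexane-1-carboxylic acid
Conditions: RuCl3·xH2O (5 mol %), NaIO4 (excess), CCl4/MeCN/H2O, 23 °C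
Reagents that add atoms: sodium periodate, [Na+].[O-]I(=O)(=O)=O; water, O
Why: Ruthenium tetroxide oxidation (Sharpless RuCl3/NaIO4) degrades the benzene ring to a carboxylic acid and keeps the ipso carbon as C19; saturated ketones are inert, no C=C is present yet, and the near-neutral biphasic medium should not enolise the hindered C5–H.

Step 4
Reactants: 8 (1S,2R)-1-methyl-3-oxo-2-(3-oxobutyl)cyclohexane-1-carboxylic acid
Product: 9 methyl (1S,2R)-1-methyl-3-oxo-2-(3-oxobutyl)cyclohexane-1-carboxylate
Conditions: TMSCHN2, toluene/MeOH, 0 → 23 °C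
Reagents that add atoms: (trimethylsilyl)diazomethane, C[Si](C)(C)C=[N+]=[N-]
Why: Neutral O-methylation of the carboxylic acid with (trimethylsilyl)diazomethane/methanol touches neither ketone nor the C5 centre.

Step 5
Reactants: 9 methyl (1S,2R)-1-methyl-3-oxo-2-(3-oxobutyl)cyclohexane-1-carboxylate
Product: 10 methyl (1S,8aS)-1-methyl-6-oxo-1,2,3,4,6,7,8,8a-octahydronaphthalene-1-carboxylate
Conditions: NaOMe (0.5 equiv), MeOH, 0 → 23 °C; AcOH quench at full conversion
Reagents that add atoms: none
Why: Intramolecular aldol condensation (second stage of a Robinson annulation) in which the methyl-ketone enolate (C9) adds to the C10 carbonyl and the ketol dehydrates by E1cB to the C9=C10 enone; methoxide in methanol is degenerate toward the methyl ester, and the tertiary C5–H next to quaternary C4 should exchange far more slowly than C9–H.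

Step 6
Reactants: 10 methyl (1S,8aS)-1-methyl-6-oxo-1,2,3,4,6,7,8,8a-octahydronaphthalene-1-carboxylate; 11 methyllithium; 12 methyl bromoacetate
Product: 15 methyl (1S,4aS,5R,8aS)-5-(2-methoxy-2-oxoethyl)-1,4a-dimethyl-6-oxodecahydronaphthalene-1-carboxylate, via lithium dimethylcuprate 13 (not isolated), via lithium enolate 14 (not isolated)
Conditions: 11 (2 equiv), CuI (1 equiv), Et2O, 0 °C; 10, −20 → 0 °C; then THF/DMPU, 12 (4 equiv), −40 → 0 °C; NH4Cl/NH3 work-up
Reagents that add atoms: copper(I) iodide, [Cu+].[I-] (copper in 13 only)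
Why: The Gilman reagent adds its methyl to the ring-fusion β-carbon C10 (Cu(III) intermediate, reductive elimination) to give lithium enolate 14 with the double bond fixed at C8=C9, which is then C-alkylated by the α-bromo ester in a polar medium (SN2); this is the classical cuprate addition/regiospecific enolate trapping of Δ1(9)-2-octalones, and no ring is closed. At C10 the methyl should enter on the face of H-5, because the antiparallel (axial on ring B) trajectory leading to the flexible cis-decalin is intrinsically preferred for such octalones and the opposite face is further blocked by the axial C18 methyl on C4 (1,3 to C10). At C9 the enolate of the cis-fused bicycle should be attacked on its convex face, syn to the new C20 methyl and anti to the pseudoaxial C1 bond, because ring A with its quaternary C4 covers the concave face. The step needs 1,4- over 1,2-addition with the esters left alone (secured by the soft cuprate), C-alkylation without enolate equilibration toward C7 (reactive bromoacetate in excess, DMPU, ≤0 °C), and a kinetic quench so that C9 is not epimerised.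

Step 7
Reactants: 15 methyl (1S,4aS,5R,8aS)-5-(2-methoxy-2-oxoethyl)-1,4a-dimethyl-6-oxodecahydronaphthalene-1-carboxylate
Product: 16 methyl (1S,4aR,5S,8aS)-5-(2-methoxy-2-oxoethyl)-1,4a-dimethyl-6-methylidenedecahydronaphthalene-1-carboxylate
Conditions: Zn, CH2Br2, TiCl4, THF (reagent aged at 0–5 °C); then 15, CH2Cl2, 0 → 23 °C
Reagents that add atoms: dibromomethane, BrCBr
Why: Takai–Lombardo methylenation, in which the non-basic Zn/Ti gem-dimetallic reagent converts the C8 ketone into the exocyclic methylene without enolising C9 and leaves both esters untouched.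

Step 8
Reactants: 16 methyl (1S,4aR,5S,8aS)-5-(2-methoxy-2-oxoethyl)-1,4a-dimethyl-6-methylidenedecahydronaphthalene-1-carboxylate
Product: 17 methyl (1S,4aR,5S,8aS)-5-(2-hydroxyethyl)-1,4a-dimethyl-6-methylidenedecahydronaphthalene-1-carboxylate
Conditions: DIBAL-H (2.3 equiv), CH2Cl2, −78 °C; Rochelle salt work-up
Reagents that add atoms: none
Why: Sterically controlled chemoselective hydride reduction, in which DIBAL-H reduces the unhindered primary acetate ester (C12) at −78 °C while the neopentyl-like C19 ester on quaternary C4 should remain intact.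

Step 9
Reactants: 17 methyl (1S,4aR,5S,8aS)-5-(2-hydroxyethyl)-1,4a-dimethyl-6-methylidenedecahydronaphthalene-1-carboxylate
Product: 18 methyl (1S,4aR,5S,8aS)-5-(2-iodoethyl)-1,4a-dimethyl-6-methylidenedecahydronaphthalene-1-carboxylate
Conditions: I2, PPh3, imidazole, CH2Cl2, 0 → 23 °C
Reagents that add atoms: iodine, II
Why: Appel-type iodination (PPh3/I2/imidazole) of the primary alcohol by SN2 at C12, neutral toward the ester and the 1,1-disubstituted alkene.

Step 10
Reactants: 19 but-2-yne-1,4-diol
Product: 21 (Z)-2-iodobut-2-ene-1,4-diol, via cyclic alkenylalanate 20 (not isolated)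
Conditions: Red-Al (2 equiv), THF, 0 → 23 °C; then I2, THF, −78 → 0 °C
Reagents that add atoms: iodine, II; Red-Al, [Na+].COCCO[AlH2-]OCCOC (aluminium in 20 only)
Why: Hydroxyl-directed trans-hydroalumination of the propargylic diol gives a cyclic alkenylalanate whose C–Al bond is cleaved by iodine with retention, so H and I are anti and the two CH2OH groups trans (Z iodide).

Step 11
Reactants: 21 (Z)-2-iodobut-2-ene-1,4-diol
Product: 22 (Z)-1,4-bis[(tert-butyldimethylsilyl)oxy]-2-iodobut-2-ene
Conditions: TBSCl (2.4 equiv), imidazole, DMF, 23 °C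
Reagents that add atoms: tert-butyldimethylsilyl chloride, CC(C)(C)[Si](C)(C)Cl
Why: Standard silylation of both primary allylic alcohols removes the acidic protons before the organozinc step.

Step 12
Reactants: 18 methyl (1S,4aR,5S,8aS)-5-(2-iodoethyl)-1,4a-dimethyl-6-methylidenedecahydronaphthalene-1-carboxylate; 22 (Z)-1,4-bis[(tert-butyldimethylsilyl)oxy]-2-iodobut-2-ene
Product: 24 methyl (1S,4aR,5S,8aS)-5-[(3E)-5-[(tert-butyldimethylsilyl)oxy]-3-{[(tert-butyldimethylsilyl)oxy]methyl}pent-3-en-1-yl]-1,4a-dimethyl-6-methylidenedecahydronaphthalene-1-carboxylate, via alkylzinc iodide 23 (not isolated)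
Conditions: 18, Zn dust (activated with BrCH2CH2Br/TMSCl), LiCl, THF, 40 °C; then 22, PdCl2(dppf) (5 mol %), THF/DMA, 40 °C
Reagents that add atoms: zinc, [Zn] (zinc in 23 only)
Why: Negishi coupling, in which LiCl-assisted zinc insertion into the primary iodide gives an ester-tolerant alkylzinc and Pd-catalysed sp3–sp2 coupling with the vinyl iodide proceeds with retention of alkene geometry, forming C12–C13 with C12 cis to C15 (E alkene).

Step 13
Reactants: 24 methyl (1S,4aR,5S,8aS)-5-[(3E)-5-[(tert-butyldimethylsilyl)oxy]-3-{[(tert-butyldimethylsilyl)oxy]methyl}pent-3-en-1-yl]-1,4a-dimethyl-6-methylidenedecahydronaphthalene-1-carboxylate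
Product: 25 methyl (1S,4aR,5S,8aS)-5-[(3E)-5-hydroxy-3-(hydroxymethyl)pent-3-en-1-yl]-1,4a-dimethyl-6-methylidenedecahydronaphthalene-1-carboxylate
Conditions: TBAF, THF, 0 → 23 °C
Reagents that add atoms: none
Why: Fluoride cleavage of the two silyl ethers liberates the diol, while the hindered methyl ester and both alkenes are inert.

**Compound list**

1 | 3-methylcyclohex-2-en-1-one | CC1=CC(=O)CCC1 | starting material
2 | phenyllithium | [Li]c1ccccc1 | starting material
3 | dimethyl(phenyl)aluminium | C[Al](C)c1ccccc1 | intermediate (not isolated)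
4 | dimethylaluminium (S)-3-methyl-3-phenylcyclohex-1-en-1-olate | C[Al](C)OC1=C[C@@](C)(c2ccccc2)CCC1 | intermediate (not isolated)
5 | (S)-trimethyl[(3-methyl-3-phenylcyclohex-1-en-1-yl)oxy]silane | C[Si](C)(C)OC1=C[C@@](C)(c2ccccc2)CCC1 | intermediate
6 | methyl vinyl ketone (but-3-en-2-one) | CC(=O)C=C | starting material
7 | (2R,3S)-3-methyl-2-(3-oxobutyl)-3-phenylcyclohexan-1-one (oxobutyl trans to phenyl) | CC(=O)CC[C@H]1C(=O)CCC[C@]1(C)c2ccccc2 | intermediate
8 | (1S,2R)-1-methyl-3-oxo-2-(3-oxobutyl)cyclohexane-1-carboxylic acid | CC(=O)CC[C@H]1C(=O)CCC[C@]1(C)C(=O)O | intermediate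
9 | methyl (1S,2R)-1-methyl-3-oxo-2-(3-oxobutyl)cyclohexane-1-carboxylate | CC(=O)CC[C@H]1C(=O)CCC[C@]1(C)C(=O)OC | intermediate
10 | methyl (1S,8aS)-1-methyl-6-oxo-1,2,3,4,6,7,8,8a-octahydronaphthalene-1-carboxylate (octalone; CO2Me cis to H-5) | O=C1CC[C@H]2C(CCC[C@]2(C)C(=O)OC)=C1 | intermediate (key-step precursor)
11 | methyllithium | [Li]C | starting material
12 | methyl bromoacetate | COC(=O)CBr | starting material
13 | lithium dimethylcuprate | [Li+].C[Cu-]C | intermediate (not isolated)
14 | lithium enolate (C8–O–Li, C8=C9) of the cis-fused C10-methyl decalone | [Li]OC1=C[C@@]2(C)CCC[C@](C)(C(=O)OC)[C@H]2CC1 | intermediate (not isolated)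
15 | methyl (1S,4aS,5R,8aS)-5-(2-methoxy-2-oxoethyl)-1,4a-dimethyl-6-oxodecahydronaphthalene-1-carboxylate (cis-decalone; H-5, C20, C11 and C19 ester on one face) | O=C1CC[C@H]2[C@](C)(CCC[C@]2(C)C(=O)OC)[C@H]1CC(=O)OC | intermediate (key-step product)
16 | methyl (1S,4aR,5S,8aS)-5-(2-methoxy-2-oxoethyl)-1,4a-dimethyl-6-methylidenedecahydronaphthalene-1-carboxylate | C=C1CC[C@H]2[C@](C)(CCC[C@]2(C)C(=O)OC)[C@H]1CC(=O)OC | intermediate
17 | methyl (1S,4aR,5S,8aS)-5-(2-hydroxyethyl)-1,4a-dimethyl-6-methylidenedecahydronaphthalene-1-carboxylate | C=C1CC[C@H]2[C@](C)(CCC[C@]2(C)C(=O)OC)[C@H]1CCO | intermediate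
18 | methyl (1S,4aR,5S,8aS)-5-(2-iodoethyl)-1,4a-dimethyl-6-methylidenedecahydronaphthalene-1-carboxylate | C=C1CC[C@H]2[C@](C)(CCC[C@]2(C)C(=O)OC)[C@H]1CCI | intermediate
19 | but-2-yne-1,4-diol | OCC#CCO | starting material
20 | sodium cyclic (Z)-alkenylalanate from trans-hydroalumination (remote hydroxyl drawn free) | [Na+].COCCO[Al-]1(OCCOC)OC/C=C1/CO | intermediate (not isolated)
21 | (Z)-2-iodobut-2-ene-1,4-diol | OC/C(I)=C/CO | intermediate
22 | (Z)-1,4-bis[(tert-butyldimethylsilyl)oxy]-2-iodobut-2-ene | CC(C)(C)[Si](C)(C)OC/C(I)=C/CO[Si](C)(C)C(C)(C)C | intermediate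
23 | alkylzinc iodide from 18 (C12–ZnI) | C=C1CC[C@H]2[C@](C)(CCC[C@]2(C)C(=O)OC)[C@H]1CC[Zn]I | intermediate (not isolated)
24 | bis-TBS ether of the target (3E side chain) | C=C1CC[C@H]2[C@](C)(CCC[C@]2(C)C(=O)OC)[C@H]1CC/C(=C\CO[Si](C)(C)C(C)(C)C)CO[Si](C)(C)C(C)(C)C | intermediate
25 | methyl (1S,4aR,5S,8aS)-5-[(3E)-5-hydroxy-3-(hydroxymethyl)pent-3-en-1-yl]-1,4a-dimethyl-6-methylidenedecahydronaphthalene-1-carboxylate | C=C1CC[C@H]2[C@](C)(CCC[C@]2(C)C(=O)OC)[C@H]1CC/C(=C\CO)CO | target

**Totals and risks**

Total step count: 13. Longest linear sequence: 11 (steps 1–9, 12, 13); steps 10–11 make the vinyl iodide in parallel.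

The three steps most likely to fail:

1. Step 6 (key step). The hindered, copper-containing enolate may alkylate slowly, so that proton transfer from the acidic bromoacetate or to the product ketone returns the plain methyl adduct or moves alkylation to C7, and residual cuprate may consume the electrophile. Fallback: setting out from 10, the same cuprate addition would be quenched with allyl bromide, which is more reactive and has no acidic C–H, to give allyl ketone F1. As no other C=C is present, RuCl3/NaIO4 cleavage of the terminal alkene would give keto acid F2, and methylation with TMSCHN2 rejoins the route at 15.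

2. Step 2. Bond formation at the neopentyl enol-ether carbon may be slow under Lewis acid, the vinyl ketone may polymerise, and facial selectivity may erode if the mixture has to be warmed. Fallback: setting out from 5, methyllithium would unmask the aluminium-free lithium enolate F3. Its anionic Michael addition to 3-(trimethylsilyl)but-3-en-2-one (a non-polymerising acceptor that gives a stabilised α-silyl enolate) would afford silyl diketone F4, and fluoride-mediated protodesilylation (KF, aqueous MeOH) returns to 7.

3. Step 5. Enolisation toward C5 in the diketone, or dienolate formation in the product, may erode the C5 configuration during base-mediated ring closure, since neither epimer is strongly favoured. Fallback: setting out from 9, the closure would be run to completion without regard to C5 and the octalone C5 epimer F5 separated from 10 by chromatography (they are diastereomers). F5 would be re-equilibrated with DBU in toluene and recycled, so that material converges on 10 by a separation/recycle loop instead of kinetic preservation.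

Further compounds
F1 | step 6 | methyl (1S,4aS,5R,8aS)-1,4a-dimethyl-6-oxo-5-(prop-2-en-1-yl)decahydronaphthalene-1-carboxylate | O=C1CC[C@H]2[C@](C)(CCC[C@]2(C)C(=O)OC)[C@H]1CC=C
F2 | step 6 | methyl (1S,4aS,5R,8aS)-5-(carboxymethyl)-1,4a-dimethyl-6-oxodecahydronaphthalene-1-carboxylate | O=C1CC[C@H]2[C@](C)(CCC[C@]2(C)C(=O)OC)[C@H]1CC(=O)O
F3 | step 2 | lithium (S)-3-methyl-3-phenylcyclohex-1-en-1-olate | [Li]OC1=C[C@@](C)(c2ccccc2)CCC1
F4 | step 2 | (2R,3S)-3-methyl-2-[3-oxo-2-(trimethylsilyl)butyl]-3-phenylcyclohexan-1-one (both epimers at the silyl-bearing carbon) | CC(=O)C(C[C@H]1C(=O)CCC[C@]1(C)c2ccccc2)[Si](C)(C)C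
F5 | step 5 | methyl (1S,8aR)-1-methyl-6-oxo-1,2,3,4,6,7,8,8a-octahydronaphthalene-1-carboxylate | O=C1CC[C@@H]2C(CCC[C@]2(C)C(=O)OC)=C1
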